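## Retrosynthetic overview

1. The target is reached by hydrogenolysis of five benzyl ethers, preceded by C-acylation at C1 of ring C with (R)-2-methylbutanoyl chloride; the only stereocentre comes from the chiral pool.
2. Ring C is numbered C1 (acyl), C2/C4/C6 (oxygen), C3 (CH2 to acetyl ring A), C5 (CH2 to isobutyryl ring B). The strategy rests on reading C3–C4(O)–C5, with its two different arylmethyl arms, as the enol ether of an open-chain 1,5-diarylpentan-3-one, and C2–C1–C6 as a malonyl unit. Ring C is therefore closed last, by forming C2–C3 and C5–C6 with malonyl dichloride.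
3. The enol oxygen (O4) is capped as a benzyl ether rather than a silyl ether, so that the second acylation has to go to C5; the cap leaves with the other benzyl groups at the end.
4. The diaryl ketone comes from 1,3-bis(diethoxyphosphoryl)propan-2-one by two Horner–Wadsworth–Emmons reactions (ring B aldehyde, then ring A aldehyde) and saturation of both alkenes.
5. Rings A and B are both made from 2,4,6-trihydroxytoluene (C-acylation, di-O-benzylation, O-methylation, formylation). Ring order: A and B present from the start, C formed last.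

Key step: step 13

Shorthand: ArA = 3-acetyl-2,6-bis(benzyloxy)-4-methoxy-5-methylphenyl; ArB = 2,6-bis(benzyloxy)-4-methoxy-5-methyl-3-(2-methylpropanoyl)phenyl.

Assumption: enol ether 17 is used as the mixture of double-bond isomers that the elimination gives (toward ring A or ring B, E or Z), because every isomer holds the same C3–C4(O)–C5 unit and leads to the same ring C; the Z isomer with the double bond on the ring A side is the one named and listed.

## Route

Step 1
Reactants: 1 2,4,6-trihydroxytoluene
Product: 2 1-(2,4,6-trihydroxy-3-methylphenyl)ethan-1-one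
Conditions: AcCl (1.1 equiv), AlCl3 (3 equiv), PhNO2–CH2Cl2, 0 °C → rt; aq. HCl
Reagents that add atoms: acetyl chloride CC(=O)Cl
Why: Friedel–Crafts C-acylation of the phloroglucinol nucleus, whose two free positions are equivalent, should stop after one acyl group because the first ketone deactivates the ring.

Step 2
Reactants: 2 1-(2,4,6-trihydroxy-3-methylphenyl)ethan-1-one
Product: 3 1-[4,6-bis(benzyloxy)-2-hydroxy-3-methylphenyl]ethan-1-one
Conditions: BnBr (2.1 equiv), K2CO3 (2.2 equiv), DMF, rt
Reagents that add atoms: benzyl bromide BrCc1ccccc1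
Why: Williamson etherification should take the unchelated para-hydroxyl first and then the ortho-hydroxyl flanked by C–H, leaving the hydroxyl wedged between methyl and acetyl and hydrogen-bonded to the carbonyl; a minor regioisomer would be removed by chromatography and the assignment checked by NOE.

Step 3
Reactants: 3 1-[4,6-bis(benzyloxy)-2-hydroxy-3-methylphenyl]ethan-1-one
Product: 4 1-[4,6-bis(benzyloxy)-2-methoxy-3-methylphenyl]ethan-1-one
Conditions: MeI (3 equiv), K2CO3, DMF, 50 °C
Reagents that add atoms: iodomethane CI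
Why: Williamson methylation under more forcing conditions should etherify the remaining chelated hydroxyl, which fixes the methoxy group between methyl and acetyl as in ring A.

Step 4
Reactants: 4 1-[4,6-bis(benzyloxy)-2-methoxy-3-methylphenyl]ethan-1-one
Product: 6 3-acetyl-2,6-bis(benzyloxy)-4-methoxy-5-methylbenzaldehyde, via iminium chloride 5 (not isolated)
Conditions: POCl3 (1.5 equiv), DMF, 0 °C → rt; then aq. NaOAc
Reagents that add atoms: N,N-dimethylformamide CN(C)C=O; water O
Why: Vilsmeier–Haack formylation should attack the only free ring position, activated by two ortho benzyloxy groups and a para methoxy group, at a temperature at which the twisted, hindered acetyl group is not yet converted into a chlorovinyl aldehyde; aqueous acetate then hydrolyses the iminium salt.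

Step 5
Reactants: 1 2,4,6-trihydroxytoluene
Product: 7 2-methyl-1-(2,4,6-trihydroxy-3-methylphenyl)propan-1-one
Conditions: iPrCOCl (1.1 equiv), AlCl3 (3 equiv), PhNO2–CH2Cl2, 0 °C → rt; aq. HCl
Reagents that add atoms: 2-methylpropanoyl chloride CC(C)C(=O)Cl
Why: Friedel–Crafts C-acylation as in step 1, limited to one acyl group by deactivation of the ring.

Step 6
Reactants: 7 2-methyl-1-(2,4,6-trihydroxy-3-methylphenyl)propan-1-one
Product: 8 1-[4,6-bis(benzyloxy)-2-hydroxy-3-methylphenyl]-2-methylpropan-1-one
Conditions: BnBr (2.1 equiv), K2CO3 (2.2 equiv), DMF, rt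
Reagents that add atoms: benzyl bromide BrCc1ccccc1
Why: Williamson etherification with the same order of reactivity as in step 2 (para-hydroxyl, then the ortho-hydroxyl next to C–H), the hydroxyl between methyl and acyl staying free.

Step 7
Reactants: 8 1-[4,6-bis(benzyloxy)-2-hydroxy-3-methylphenyl]-2-methylpropan-1-one
Product: 9 1-[4,6-bis(benzyloxy)-2-methoxy-3-methylphenyl]-2-methylpropan-1-one
Conditions: MeI (3 equiv), K2CO3, DMF, 50 °C
Reagents that add atoms: iodomethane CI
Why: Williamson methylation of the last, chelated hydroxyl places the methoxy group between methyl and isobutyryl as in ring B.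

Step 8
Reactants: 9 1-[4,6-bis(benzyloxy)-2-methoxy-3-methylphenyl]-2-methylpropan-1-one
Product: 11 2,6-bis(benzyloxy)-4-methoxy-5-methyl-3-(2-methylpropanoyl)benzaldehyde, via iminium chloride 10 (not isolated)
Conditions: POCl3 (1.5 equiv), DMF, 0 °C → rt; then aq. NaOAc
Reagents that add atoms: N,N-dimethylformamide CN(C)C=O; water O
Why: Vilsmeier–Haack formylation at the single free, trialkoxy-activated ring position; the isobutyryl ketone has no enolisable methyl group and should not interfere.

Step 9
Reactants: 11 2,6-bis(benzyloxy)-4-methoxy-5-methyl-3-(2-methylpropanoyl)benzaldehyde; 12 1,3-bis(diethoxyphosphoryl)propan-2-one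
Product: 13 diethyl [(3E)-4-ArB-2-oxobut-3-en-1-yl]phosphonate
Conditions: 12 (2 equiv), NaH (1.05 equiv), THF, 0 °C; then 11, 0 °C → rt
Reagents that add atoms: none
Why: Horner–Wadsworth–Emmons olefination with the bisphosphonate in excess should give the (E)-enone after a single olefination and keep the second phosphonate for the next coupling.

Step 10
Reactants: 13 diethyl [(3E)-4-ArB-2-oxobut-3-en-1-yl]phosphonate; 6 3-acetyl-2,6-bis(benzyloxy)-4-methoxy-5-methylbenzaldehyde
Product: 14 (1E,4E)-1-ArA-5-ArB-penta-1,4-dien-3-one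
Conditions: LiCl, DBU, MeCN–THF, rt
Reagents that add atoms: none
Why: Horner–Wadsworth–Emmons olefination under Masamune–Roush conditions should deprotonate only the β-ketophosphonate, so that the methyl ketone of aldehyde 6 stays out of aldol condensation, and give the (E,E)-dienone.

Step 11
Reactants: 14 (1E,4E)-1-ArA-5-ArB-penta-1,4-dien-3-one
Product: 15 1-ArA-5-ArB-pentan-3-one
Conditions: H2 (1 atm), 10% Pd/C, Ph2S (0.01 equiv), EtOAc, rt
Reagents that add atoms: none
Why: Catalytic hydrogenation over sulfide-poisoned palladium should saturate both enone double bonds while the poisoned surface leaves aryl benzyl ethers and aryl ketones untouched.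

Step 12
Reactants: 15 1-ArA-5-ArB-pentan-3-one
Product: 17 (2Z)-3-(benzyloxy)-1-ArA-5-ArB-pent-2-ene (benzyl enol ether of 15), via dibenzyl ketal 16 (not isolated)
Conditions: PhCH2OSiMe3 (2.5 equiv), Me3SiOTf (0.1 equiv), CH2Cl2, −78 → −20 °C; then iPr2NEt (1.5 equiv), Me3SiOTf (1.2 equiv), −20 °C → rt; K2CO3, MeOH, 0 °C
Reagents that add atoms: benzyloxytrimethylsilane C[Si](C)(C)OCc1ccccc1
Why: Silyl triflate-catalysed ketalisation with the alkoxysilane should occur only at the unhindered dialkyl ketone (both aryl ketones are di-ortho-substituted), and Me3SiOTf with a hindered amine then removes one benzyloxy group from the ketal (oxocarbenium formation, α-deprotonation) to give the enol ether, the carbonate/methanol work-up cleaving any trimethylsilyl enol ether formed at the acetyl group.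

Step 13
Reactants: 17 (2Z)-3-(benzyloxy)-1-ArA-5-ArB-pent-2-ene; 18 malonyl dichloride
Product: 20 4-(ArA-methyl)-5-(benzyloxy)-6-(ArB-methyl)benzene-1,3-diol (ring C with C1–H and O4 benzylated), via acyl chloride 19 (not isolated)
Conditions: 18 (1.05 equiv) added slowly, Et2O, 0.02 M, −20 °C → rt, N2, no base; then aq. NaHCO3
Reagents that add atoms: none
Why: The enol ether carbon C3 attacks one acyl chloride group of 18 (uncatalysed C-acylation of an enol ether by a very electrophilic chloride) and loss of HCl gives the β-benzyloxy enone 19 with O4 still capped; acid-mediated γ-enolisation toward C5 then lets C5 attack the second acyl chloride, and the 5-benzyloxycyclohexene-1,3-dione so formed tautomerises to the resorcinol 20. The closest known reaction is the Effenberger annulation of ketone alkyl enol ethers with malonyl dichloride, which leads to 5-alkoxyresorcinols from open-chain enol ethers and to α,α′-bridged triones from cyclohexanone enol ethers. Ring C closes by an intramolecular vinylogous Claisen-type C-acylation, 6-exo-trig at the acyl carbon, and no stereocentre is formed. The step needs closure through C5 and not through O4, and the benzyl cap secures this, since silyl enol ethers of open-chain ketones lose silicon after the first acylation and then close through oxygen to 4-hydroxy-2-pyranones. It also needs the central enol ether to be the only nucleophile: the di-ortho-substituted aryl ketones of rings A and B do not enolise without base or Lewis acid, rings A and B have no free position, and dilution with slow addition holds back intermolecular acylation. Every double-bond isomer of 17 places the two arms on C3 and C5 and so gives the same product.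

Step 14
Reactants: 21 (R)-2-methylbutanoic acid
Product: 22 (R)-2-methylbutanoyl chloride
Conditions: (COCl)2 (1.2 equiv), DMF (cat.), CH2Cl2, 0 °C → rt; volatiles removed cold, used at once
Reagents that add atoms: oxalyl chloride O=C(Cl)C(=O)Cl
Why: Acid chloride formation through the chloroiminium (Vilsmeier-type) catalyst under amine-free conditions should leave the α-stereocentre untouched.

Step 15
Reactants: 20 4-(ArA-methyl)-5-(benzyloxy)-6-(ArB-methyl)benzene-1,3-diol; 22 (R)-2-methylbutanoyl chloride
Product: 23 (2R)-1-[4-(benzyloxy)-2,6-dihydroxy-3-(ArA-methyl)-5-(ArB-methyl)phenyl]-2-methylbutan-1-one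
Conditions: 22 (1.5 equiv), BF3·OEt2 (3 equiv), CH2Cl2, −20 °C → rt; aq. NaHCO3; then K2CO3, MeOH, 0 °C
Reagents that add atoms: none
Why: Friedel–Crafts C-acylation (any aryl ester formed first undergoing a Fries shift) can only occur at C1, the one unsubstituted carbon of the three rings, and BF3 is chosen because it neither cleaves the methoxy groups ortho to the ring A and ring B ketones nor needs a base that could epimerise the (R)-centre; the brief methanolysis removes residual O-esters.

Step 16
Reactants: 23 (2R)-1-[4-(benzyloxy)-2,6-dihydroxy-3-(ArA-methyl)-5-(ArB-methyl)phenyl]-2-methylbutan-1-one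
Product: 24 (2R)-1-[3-[(3-acetyl-2,6-dihydroxy-4-methoxy-5-methylphenyl)methyl]-5-{[2,6-dihydroxy-4-methoxy-5-methyl-3-(2-methylpropanoyl)phenyl]methyl}-2,4,6-trihydroxyphenyl]-2-methylbutan-1-one (target)
Conditions: H2 (1 atm), 10% Pd/C, EtOAc–MeOH, rt
Reagents that add atoms: none
Why: Hydrogenolysis of the five aryl benzyl ethers under neutral conditions should release the seven phenols without touching the chelated aryl ketones, the diarylmethane bridges or the stereocentre.

## Compound list

1 | 2,4,6-trihydroxytoluene | Cc1c(O)cc(O)cc1O | starting material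
2 | 1-(2,4,6-trihydroxy-3-methylphenyl)ethan-1-one | CC(=O)c1c(O)cc(O)c(C)c1O | intermediate
3 | 1-[4,6-bis(benzyloxy)-2-hydroxy-3-methylphenyl]ethan-1-one | CC(=O)c1c(OCc2ccccc2)cc(OCc2ccccc2)c(C)c1O | intermediate
4 | 1-[4,6-bis(benzyloxy)-2-methoxy-3-methylphenyl]ethan-1-one | CC(=O)c1c(OCc2ccccc2)cc(OCc2ccccc2)c(C)c1OC | intermediate
5 | N-(ArA-methylidene)-N-methylmethanaminium chloride (Vilsmeier iminium salt, not isolated) | C[N+](C)=Cc1c(OCc2ccccc2)c(C(C)=O)c(OC)c(C)c1OCc1ccccc1.[Cl-] | intermediate
6 | 3-acetyl-2,6-bis(benzyloxy)-4-methoxy-5-methylbenzaldehyde (ring A aldehyde) | O=Cc1c(OCc2ccccc2)c(C(C)=O)c(OC)c(C)c1OCc1ccccc1 | intermediate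
7 | 2-methyl-1-(2,4,6-trihydroxy-3-methylphenyl)propan-1-one | CC(C)C(=O)c1c(O)cc(O)c(C)c1O | intermediate
8 | 1-[4,6-bis(benzyloxy)-2-hydroxy-3-methylphenyl]-2-methylpropan-1-one | CC(C)C(=O)c1c(OCc2ccccc2)cc(OCc2ccccc2)c(C)c1O | intermediate
9 | 1-[4,6-bis(benzyloxy)-2-methoxy-3-methylphenyl]-2-methylpropan-1-one | CC(C)C(=O)c1c(OCc2ccccc2)cc(OCc2ccccc2)c(C)c1OC | intermediate
10 | N-(ArB-methylidene)-N-methylmethanaminium chloride (Vilsmeier iminium salt, not isolated) | C[N+](C)=Cc1c(OCc2ccccc2)c(C(=O)C(C)C)c(OC)c(C)c1OCc1ccccc1.[Cl-] | intermediate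
11 | 2,6-bis(benzyloxy)-4-methoxy-5-methyl-3-(2-methylpropanoyl)benzaldehyde (ring B aldehyde) | O=Cc1c(OCc2ccccc2)c(C(=O)C(C)C)c(OC)c(C)c1OCc1ccccc1 | intermediate
12 | 1,3-bis(diethoxyphosphoryl)propan-2-one | CCOP(=O)(OCC)CC(=O)CP(=O)(OCC)OCC | starting material
13 | diethyl [(3E)-4-ArB-2-oxobut-3-en-1-yl]phosphonate | CCOP(=O)(OCC)CC(=O)/C=C/c1c(OCc2ccccc2)c(C(=O)C(C)C)c(OC)c(C)c1OCc1ccccc1 | intermediate
14 | (1E,4E)-1-ArA-5-ArB-penta-1,4-dien-3-one | O=C(/C=C/c1c(OCc2ccccc2)c(C(C)=O)c(OC)c(C)c1OCc1ccccc1)/C=C/c1c(OCc2ccccc2)c(C(=O)C(C)C)c(OC)c(C)c1OCc1ccccc1 | intermediate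
15 | 1-ArA-5-ArB-pentan-3-one | O=C(CCc1c(OCc2ccccc2)c(C(C)=O)c(OC)c(C)c1OCc1ccccc1)CCc1c(OCc2ccccc2)c(C(=O)C(C)C)c(OC)c(C)c1OCc1ccccc1 | intermediate
16 | 3,3-bis(benzyloxy)-1-ArA-5-ArB-pentane (dibenzyl ketal, not isolated) | O(Cc1ccccc1)C(CCc1c(OCc2ccccc2)c(C(C)=O)c(OC)c(C)c1OCc1ccccc1)(CCc1c(OCc2ccccc2)c(C(=O)C(C)C)c(OC)c(C)c1OCc1ccccc1)OCc1ccccc1 | intermediate
17 | (2Z)-3-(benzyloxy)-1-ArA-5-ArB-pent-2-ene (benzyl enol ether; used with its double-bond isomers) | C(c1ccccc1)O/C(CCc1c(OCc2ccccc2)c(C(=O)C(C)C)c(OC)c(C)c1OCc1ccccc1)=C\Cc1c(OCc2ccccc2)c(C(C)=O)c(OC)c(C)c1OCc1ccccc1 | intermediate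
18 | malonyl dichloride | O=C(Cl)CC(=O)Cl | starting material
19 | 4-(ArA-methyl)-5-(benzyloxy)-3-oxo-7-ArB-hept-4-enoyl chloride (not isolated) | O=C(Cl)CC(=O)C(Cc1c(OCc2ccccc2)c(C(C)=O)c(OC)c(C)c1OCc1ccccc1)=C(CCc1c(OCc2ccccc2)c(C(=O)C(C)C)c(OC)c(C)c1OCc1ccccc1)OCc1ccccc1 | intermediate
20 | 4-(ArA-methyl)-5-(benzyloxy)-6-(ArB-methyl)benzene-1,3-diol | Oc1cc(O)c(Cc2c(OCc3ccccc3)c(C(=O)C(C)C)c(OC)c(C)c2OCc2ccccc2)c(OCc2ccccc2)c1Cc1c(OCc2ccccc2)c(C(C)=O)c(OC)c(C)c1OCc1ccccc1 | intermediate
21 | (R)-2-methylbutanoic acid | CC[C@@H](C)C(=O)O | starting material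
22 | (R)-2-methylbutanoyl chloride | CC[C@@H](C)C(=O)Cl | intermediate
23 | (2R)-1-[4-(benzyloxy)-2,6-dihydroxy-3-(ArA-methyl)-5-(ArB-methyl)phenyl]-2-methylbutan-1-one | CC[C@@H](C)C(=O)c1c(O)c(Cc2c(OCc3ccccc3)c(C(C)=O)c(OC)c(C)c2OCc2ccccc2)c(OCc2ccccc2)c(Cc2c(OCc3ccccc3)c(C(=O)C(C)C)c(OC)c(C)c2OCc2ccccc2)c1O | intermediate
24 | (2R)-1-[3-[(3-acetyl-2,6-dihydroxy-4-methoxy-5-methylphenyl)methyl]-5-{[2,6-dihydroxy-4-methoxy-5-methyl-3-(2-methylpropanoyl)phenyl]methyl}-2,4,6-trihydroxyphenyl]-2-methylbutan-1-one | CC[C@@H](C)C(=O)c1c(O)c(Cc2c(O)c(C)c(OC)c(C(C)=O)c2O)c(O)c(Cc2c(O)c(C)c(OC)c(C(=O)C(C)C)c2O)c1O | target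

## Step count and risks

Total steps: 16. Longest linear sequence: 11 steps (5, 6, 7, 8, 9, 10, 11, 12, 13, 15, 16).

Steps most likely to fail:

1. Step 13. The oxocarbenium stage may lose its benzyl cap to chloride, after which closure runs through the enol oxygen instead of C5; intermolecular acylation may also outrun the ring closure and give oligomers. Fallback (sets out from 22, 11 and 6, comes back at 24): ring C is taken ready-made and the arms are attached to it. Purchased benzene-1,3,5-triol would be C-acylated with 22 (AlCl3, PhNO2) to (2R)-2-methyl-1-(2,4,6-trihydroxyphenyl)butan-1-one F1, whose two free ring positions are exactly the two arm positions. Reductive Friedel–Crafts arylmethylation with aldehyde 11 (Et3SiH, CF3CO2H, CH2Cl2, 0 °C, F1 in excess) would give the mono-arm ketone (2R)-1-[3-(ArB-methyl)-2,4,6-trihydroxyphenyl]-2-methylbutan-1-one F2. A second arylmethylation with aldehyde 6 would give the tetrabenzyl ether (2R)-1-[3-(ArA-methyl)-5-(ArB-methyl)-2,4,6-trihydroxyphenyl]-2-methylbutan-1-one F3, which hydrogenolysis as in step 16 converts into 24. This gives up the ring-C-last logic and accepts statistical losses in the two arylmethylations.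

2. Step 15. BF3 may slowly ionise aryl benzyl ethers, so that benzyl cations alkylate the free C1 in competition with the hindered acyl donor, and long exposure of the boron-chelated product ketone may erode the (R)-centre. Fallback (sets out from 20, comes back at 24): the order of the last two operations is reversed so that no benzyl ether meets the Lewis acid. Hydrogenolysis of 20 (H2, Pd/C, EtOAc–MeOH) would give the heptaphenol 2-[(3-acetyl-2,6-dihydroxy-4-methoxy-5-methylphenyl)methyl]-4-{[2,6-dihydroxy-4-methoxy-5-methyl-3-(2-methylpropanoyl)phenyl]methyl}benzene-1,3,5-triol F4. Its only unsubstituted ring carbon is C1 of ring C, which would then be acylated with 22 (BF3·OEt2, CH2Cl2, 0 °C, short reaction time) while the o-hydroxy ketones of rings A and B sit as boron chelates. Phenyl esters would be cleaved by NaHCO3 in MeOH to give 24.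

3. Step 4 (its twin, step 8, has no enolisable methyl ketone and is less exposed). Electrophilic attack at the ring position between two benzyloxy groups may be slow on the fully substituted ring, and the chloroiminium reagent may instead consume the acetyl group. Fallback (sets out from 4, comes back at 6): the formyl carbon is brought in by cross-coupling. Bromination of 4 (N-bromosuccinimide, MeCN, 0 °C) would give 1-[4,6-bis(benzyloxy)-5-bromo-2-methoxy-3-methylphenyl]ethan-1-one F5. Suzuki–Miyaura coupling with vinylboronic acid pinacol ester (Pd(OAc)2, 2-dicyclohexylphosphino-2′,6′-dimethoxybiphenyl, K3PO4, toluene–H2O, 80 °C) would give 1-[4,6-bis(benzyloxy)-5-ethenyl-2-methoxy-3-methylphenyl]ethan-1-one F6. Lemieux–Johnson cleavage (OsO4 cat., NaIO4, 2,6-lutidine, dioxane–H2O) would then give aldehyde 6.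

## Further compounds

F1 | step 13 | (2R)-2-methyl-1-(2,4,6-trihydroxyphenyl)butan-1-one | CC[C@@H](C)C(=O)c1c(O)cc(O)cc1O
F2 | step 13 | (2R)-1-[3-(ArB-methyl)-2,4,6-trihydroxyphenyl]-2-methylbutan-1-one | CC[C@@H](C)C(=O)c1c(O)cc(O)c(Cc2c(OCc3ccccc3)c(C(=O)C(C)C)c(OC)c(C)c2OCc2ccccc2)c1O
F3 | step 13 | (2R)-1-[3-(ArA-methyl)-5-(ArB-methyl)-2,4,6-trihydroxyphenyl]-2-methylbutan-1-one | CC[C@@H](C)C(=O)c1c(O)c(Cc2c(OCc3ccccc3)c(C(C)=O)c(OC)c(C)c2OCc2ccccc2)c(O)c(Cc2c(OCc3ccccc3)c(C(=O)C(C)C)c(OC)c(C)c2OCc2ccccc2)c1O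
F4 | step 15 | 2-[(3-acetyl-2,6-dihydroxy-4-methoxy-5-methylphenyl)methyl]-4-{[2,6-dihydroxy-4-methoxy-5-methyl-3-(2-methylpropanoyl)phenyl]methyl}benzene-1,3,5-triol | Oc1cc(O)c(Cc2c(O)c(C(=O)C(C)C)c(OC)c(C)c2O)c(O)c1Cc1c(O)c(C(C)=O)c(OC)c(C)c1O
F5 | step 4 | 1-[4,6-bis(benzyloxy)-5-bromo-2-methoxy-3-methylphenyl]ethan-1-one | CC(=O)c1c(OCc2ccccc2)c(Br)c(OCc2ccccc2)c(C)c1OC
F6 | step 4 | 1-[4,6-bis(benzyloxy)-5-ethenyl-2-methoxy-3-methylphenyl]ethan-1-one | CC(=O)c1c(OCc2ccccc2)c(C=C)c(OCc2ccccc2)c(C)c1OC
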